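**Plan**
- The target has no stereocentres. It is a 5,7-dihydroxy-4'-methoxyisoflavone joined through C8 to C3' (ring B) of a 5,7-dihydroxy-4'-methoxyflavone.
- Enabling feature: in the pyranone ring of the isoflavone half, C3 carries the 4-methoxyphenyl ring and C2 is an O1-bound CH at the aldehyde oxidation level. C2–C3 is therefore the Cβ–Cα unit of a 2'-hydroxychalcone whose anisyl group has moved from Cβ to Cα.
- Retrosynthesis: cut the four O–benzyl bonds, then O1–C2 and C3–aryl of the isoflavone (back to a chalcone), then the biaryl bond C8–C3'. Last come the two enone C=C bonds and O1–C2 of the flavone, leading to one benzylated phloroacetophenone that is used twice.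
- Forward: one portion of the ketone is taken to the flavone (its ring C closes first) and borylated in ring B. The other portion is iodinated and condensed to an iodochalcone. Suzuki coupling joins the halves, the isoflavone ring C closes last by aryl shift and acid closure, and hydrogenolysis frees the phenols.
- Stereochemistry: nothing has to be set. The E-enones arise from thermodynamically controlled aldol dehydration and are consumed.

Key step: step 8

Assumption: iodination of the dibenzylated ketone is taken to occur ortho to its free hydroxyl (the position between OH and OBn), the usual site of halogenation of 2'-hydroxy-4',6'-dialkoxyacetophenones. The position of the iodine would be checked by NOE/HMBC before the material is carried on.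

**Route**

Step 1
Reactants: 1 2',4',6'-trihydroxyacetophenone
Product: 2 1-[2,4-bis(benzyloxy)-6-hydroxyphenyl]ethanone
Conditions: BnBr (2.1 equiv), K2CO3, DMF, rt
Reagents that add atoms: benzyl bromide, BrCc1ccccc1
Why: Williamson etherification with a mild base alkylates the 4-hydroxyl and one of the two equivalent ortho hydroxyls, while the remaining ortho hydroxyl is held in a strong hydrogen bond to the ketone and stays free, as is usual for phloroacetophenone.

Step 2
Reactants: 2 1-[2,4-bis(benzyloxy)-6-hydroxyphenyl]ethanone; 3 3-bromo-4-methoxybenzaldehyde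
Product: 4 (E)-1-[2,4-bis(benzyloxy)-6-hydroxyphenyl]-3-(3-bromo-4-methoxyphenyl)prop-2-en-1-one
Conditions: KOH (50% aq), EtOH/THF, rt
Reagents that add atoms: none
Why: Claisen–Schmidt aldol condensation of the methyl ketone enolate with a non-enolisable aldehyde, followed by E1cB loss of water, gives the conjugated E-enone, and the strongly basic medium holds the product as the open-chain phenoxide instead of the flavanone.

Step 3
Reactants: 4 (E)-1-[2,4-bis(benzyloxy)-6-hydroxyphenyl]-3-(3-bromo-4-methoxyphenyl)prop-2-en-1-one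
Product: 6 5,7-bis(benzyloxy)-2-(3-bromo-4-methoxyphenyl)-4H-chromen-4-one, via racemic bromoflavanone 5 (not isolated)
Conditions: I2 (10 mol %), DMSO, 120 °C
Reagents that add atoms: none
Why: Iodine-catalysed oxidative cyclisation of a 2'-hydroxychalcone in DMSO, in which oxa-Michael closure gives flavanone 5, α-iodination and loss of HI give the flavone, and DMSO turns HI back into I2, so that the aryl bromide and the benzyl ethers are not involved.

Step 4
Reactants: 6 5,7-bis(benzyloxy)-2-(3-bromo-4-methoxyphenyl)-4H-chromen-4-one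
Product: 7 5,7-bis(benzyloxy)-2-[4-methoxy-3-(4,4,5,5-tetramethyl-1,3,2-dioxaborolan-2-yl)phenyl]-4H-chromen-4-one
Conditions: B2pin2, Pd(dppf)Cl2 (5 mol %), KOAc, 1,4-dioxane, 90 °C
Reagents that add atoms: bis(pinacolato)diboron, CC1(C)OB(OC1(C)C)B1OC(C)(C)C(C)(C)O1
Why: Miyaura borylation, in which zerovalent palladium inserts into the C–Br bond and the weak base KOAc promotes boron transfer without starting a Suzuki homocoupling, while the flavone carbonyl and the benzyl ethers are inert.

Step 5
Reactants: 2 1-[2,4-bis(benzyloxy)-6-hydroxyphenyl]ethanone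
Product: 8 1-[4,6-bis(benzyloxy)-2-hydroxy-3-iodophenyl]ethanone
Conditions: BnMe3N·ICl2 (1.05 equiv), NaHCO3, CH2Cl2/MeOH, rt
Reagents that add atoms: benzyltrimethylammonium dichloroiodate, C[N+](C)(C)Cc1ccccc1.Cl[I-]Cl
Why: Electrophilic aromatic iodination of a phenol by the dichloroiodate salt is expected ortho to the free hydroxyl, at the position flanked by hydroxyl and one benzyloxy group and not at the more crowded position between two benzyloxy groups, and one equivalent at room temperature should stop at the mono-iodide without touching the methyl ketone.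

Step 6
Reactants: 8 1-[4,6-bis(benzyloxy)-2-hydroxy-3-iodophenyl]ethanone; 9 4-methoxybenzaldehyde
Product: 10 (E)-1-[4,6-bis(benzyloxy)-2-hydroxy-3-iodophenyl]-3-(4-methoxyphenyl)prop-2-en-1-one
Conditions: KOH (50% aq), EtOH/THF, rt
Reagents that add atoms: none
Why: Claisen–Schmidt condensation as in step 2, the aryl iodide being inert to hydroxide at room temperature and the aldehyde unable to enolise, so that only the crossed E-enone forms.

Step 7
Reactants: 10 (E)-1-[4,6-bis(benzyloxy)-2-hydroxy-3-iodophenyl]-3-(4-methoxyphenyl)prop-2-en-1-one; 7 5,7-bis(benzyloxy)-2-[4-methoxy-3-(4,4,5,5-tetramethyl-1,3,2-dioxaborolan-2-yl)phenyl]-4H-chromen-4-one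
Product: 11 (E)-1-{4,6-bis(benzyloxy)-3-[5-(5,7-bis(benzyloxy)-4-oxo-4H-chromen-2-yl)-2-methoxyphenyl]-2-hydroxyphenyl}-3-(4-methoxyphenyl)prop-2-en-1-one
Conditions: Pd(OAc)2 (5 mol %), SPhos (10 mol %), K3PO4, 1,4-dioxane/H2O, 80 °C
Reagents that add atoms: none
Why: Suzuki–Miyaura coupling, with the bulky electron-rich biarylphosphine SPhos chosen for a biaryl with three ortho substituents and the aryl iodide as the only site of oxidative addition, while aqueous phosphate keeps the chalcone as its open phenoxide during the coupling.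

Step 8
Reactants: 11 (E)-1-{4,6-bis(benzyloxy)-3-[5-(5,7-bis(benzyloxy)-4-oxo-4H-chromen-2-yl)-2-methoxyphenyl]-2-hydroxyphenyl}-3-(4-methoxyphenyl)prop-2-en-1-one
Product: 13 5,7-bis(benzyloxy)-8-[5-(5,7-bis(benzyloxy)-4-oxo-4H-chromen-2-yl)-2-methoxyphenyl]-3-(4-methoxyphenyl)-4H-chromen-4-one, via racemic dimethyl acetal 12 (not isolated)
Conditions: Tl(NO3)3·3H2O (1.2 equiv), MeOH/CH2Cl2, rt; filter; then 10% aq HCl, MeOH, 50 °C
Reagents that add atoms: none
Why: Trivalent thallium adds to the enone C=C at the α-carbon while methanol attacks the benzylic β-carbon; the electron-rich 4-methoxyphenyl ring then shifts from Cβ to Cα through a bridged phenonium ion as monovalent thallium leaves, and the methoxy-stabilised cation takes up a second methanol to give acetal 12. This is the known oxidative rearrangement of 2'-hydroxychalcones to 1,2-diaryl-3,3-dimethoxypropan-1-ones followed by their acid cyclisation to isoflavones, applied here to a larger substrate. In acid the acetal ionises to an oxocarbenium ion that the 2'-hydroxyl captures in a 6-exo-trig closure at oxygen (O1–C2), and loss of the second methanol gives the aromatic pyranone. No stereocentre remains, since the α-carbon of 12 forms racemic and becomes sp2. The step needs anisyl migration in preference to aurone-type closure, attack at the chalcone alkene only, and closure toward C8: the para-methoxy group makes the benzylic aryl a good migrating group, the flavone C2=C3 bond is a deactivated vinylogous ester inside an aromatic pyranone, the benzyl ethers tolerate the oxidant and dilute HCl, and the only free hydroxyl lies between the acyl group and ring B of the flavone, so that only the 8-aryl isoflavone can form.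

Step 9
Reactants: 13 5,7-bis(benzyloxy)-8-[5-(5,7-bis(benzyloxy)-4-oxo-4H-chromen-2-yl)-2-methoxyphenyl]-3-(4-methoxyphenyl)-4H-chromen-4-one
Product: 14 5,7-dihydroxy-8-[5-(5,7-dihydroxy-4-oxo-4H-chromen-2-yl)-2-methoxyphenyl]-3-(4-methoxyphenyl)-4H-chromen-4-one (CNP0117905.0)
Conditions: H2 (1 atm), 10% Pd/C, THF/MeOH, rt
Reagents that add atoms: none
Why: Hydrogenolysis of the four aryl benzyl ethers over palladium on carbon is much faster at 1 atm and room temperature than reduction of the pyranone double bonds and leaves the two methyl ethers untouched when hydrogen uptake is stopped after four equivalents.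

**Compound list**
1 | 2',4',6'-trihydroxyacetophenone | CC(=O)c1c(O)cc(O)cc1O | starting material
2 | 1-[2,4-bis(benzyloxy)-6-hydroxyphenyl]ethanone | CC(=O)c1c(O)cc(OCc2ccccc2)cc1OCc1ccccc1 | intermediate
3 | 3-bromo-4-methoxybenzaldehyde | COc1ccc(C=O)cc1Br | starting material
4 | (E)-1-[2,4-bis(benzyloxy)-6-hydroxyphenyl]-3-(3-bromo-4-methoxyphenyl)prop-2-en-1-one | COc1ccc(/C=C/C(=O)c2c(O)cc(OCc3ccccc3)cc2OCc2ccccc2)cc1Br | intermediate
5 | racemic 5,7-bis(benzyloxy)-2-(3-bromo-4-methoxyphenyl)chroman-4-one (not isolated) | COc1ccc(C2CC(=O)c3c(OCc4ccccc4)cc(OCc4ccccc4)cc3O2)cc1Br | intermediate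
6 | 5,7-bis(benzyloxy)-2-(3-bromo-4-methoxyphenyl)-4H-chromen-4-one | COc1ccc(-c2cc(=O)c3c(OCc4ccccc4)cc(OCc4ccccc4)cc3o2)cc1Br | intermediate
7 | 5,7-bis(benzyloxy)-2-[4-methoxy-3-(4,4,5,5-tetramethyl-1,3,2-dioxaborolan-2-yl)phenyl]-4H-chromen-4-one | COc1ccc(-c2cc(=O)c3c(OCc4ccccc4)cc(OCc4ccccc4)cc3o2)cc1B1OC(C)(C)C(C)(C)O1 | intermediate
8 | 1-[4,6-bis(benzyloxy)-2-hydroxy-3-iodophenyl]ethanone | CC(=O)c1c(O)c(I)c(OCc2ccccc2)cc1OCc1ccccc1 | intermediate
9 | 4-methoxybenzaldehyde | COc1ccc(C=O)cc1 | starting material
10 | (E)-1-[4,6-bis(benzyloxy)-2-hydroxy-3-iodophenyl]-3-(4-methoxyphenyl)prop-2-en-1-one | COc1ccc(/C=C/C(=O)c2c(O)c(I)c(OCc3ccccc3)cc2OCc2ccccc2)cc1 | intermediate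
11 | (E)-1-{4,6-bis(benzyloxy)-3-[5-(5,7-bis(benzyloxy)-4-oxo-4H-chromen-2-yl)-2-methoxyphenyl]-2-hydroxyphenyl}-3-(4-methoxyphenyl)prop-2-en-1-one | COc1ccc(/C=C/C(=O)c2c(O)c(-c3cc(-c4cc(=O)c5c(OCc6ccccc6)cc(OCc6ccccc6)cc5o4)ccc3OC)c(OCc3ccccc3)cc2OCc2ccccc2)cc1 | intermediate
12 | racemic 1-{4,6-bis(benzyloxy)-3-[5-(5,7-bis(benzyloxy)-4-oxo-4H-chromen-2-yl)-2-methoxyphenyl]-2-hydroxyphenyl}-3,3-dimethoxy-2-(4-methoxyphenyl)propan-1-one (not isolated) | COc1ccc(C(C(OC)OC)C(=O)c2c(O)c(-c3cc(-c4cc(=O)c5c(OCc6ccccc6)cc(OCc6ccccc6)cc5o4)ccc3OC)c(OCc3ccccc3)cc2OCc2ccccc2)cc1 | intermediate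
13 | 5,7-bis(benzyloxy)-8-[5-(5,7-bis(benzyloxy)-4-oxo-4H-chromen-2-yl)-2-methoxyphenyl]-3-(4-methoxyphenyl)-4H-chromen-4-one | COc1ccc(-c2coc3c(-c4cc(-c5cc(=O)c6c(OCc7ccccc7)cc(OCc7ccccc7)cc6o5)ccc4OC)c(OCc4ccccc4)cc(OCc4ccccc4)c3c2=O)cc1 | intermediate
14 | 5,7-dihydroxy-8-[5-(5,7-dihydroxy-4-oxo-4H-chromen-2-yl)-2-methoxyphenyl]-3-(4-methoxyphenyl)-4H-chromen-4-one | COc1ccc(-c2coc3c(-c4cc(-c5cc(=O)c6c(O)cc(O)cc6o5)ccc4OC)c(O)cc(O)c3c2=O)cc1 | target

**Count**
Total steps: 9. Longest linear sequence: 7 steps (steps 1, 2, 3, 4, 7, 8, 9); steps 5 and 6 form the shorter branch that enters at step 7.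

**Steps most likely to fail**

Step 8. The free phenol may attack the thallium-activated alkene in competition with aryl migration (aurone-type closure), the benzyloxy-substituted rings may be oxidised, or the acetal may close incompletely in acid. The fallback sets out from 11 and comes back at 13. Compound 11 would be heated with NaOAc in EtOH/THF so that the phenol closes onto the enone by oxa-Michael addition, which ties up the hydroxyl in the racemic flavanone F1. F1 would then be treated with PhI(OAc)2 and catalytic H2SO4 in HC(OMe)3. Trivalent iodine attacks C3 of the enol ether, the anisyl group moves from C2 to C3 as iodobenzene leaves, and loss of a proton from the O1-stabilised cation gives 13. This is the known thallium-free 2,3-aryl migration of flavanones to isoflavones.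

Step 7. Transmetalation at the doubly ortho-substituted iodide may be slow, so that protodeboronation of the ortho-methoxy boronate and hydrodeiodination take over, and the base may close the hydroxy enone to a flavanone. The fallback sets out from 8 and 7 and comes back at 11. The biaryl bond would be made before the enone: 8 and 7 would be coupled under the same Pd(OAc)2/SPhos/K3PO4 conditions to the biaryl methyl ketone F2, which cannot cyclise. F2 would then be condensed with 9 (KOH or Ba(OH)2, EtOH/THF, rt) in a Claisen–Schmidt reaction to give 11.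

Step 3. The benzyl ether peri to the carbonyl may be lost to HI formed at 120 °C, or the reaction may stall at the flavanone. The fallback sets out from 2 and comes back at 6, building the flavone by a Baker–Venkataraman sequence that needs no oxidant. Compound 2 would be acylated with commercial 3-bromo-4-methoxybenzoyl chloride (pyridine, DMAP) to the aryl ester F3. KOH in pyridine at 50 °C would move the aroyl group from oxygen to the enolate carbon to give the 1,3-diketone F4. Catalytic TsOH in refluxing toluene would then close and dehydrate F4 to 6.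

**Further compounds**
F1 | step 8 | racemic 5,7-bis(benzyloxy)-8-[5-(5,7-bis(benzyloxy)-4-oxo-4H-chromen-2-yl)-2-methoxyphenyl]-2-(4-methoxyphenyl)chroman-4-one | COc1ccc(C2CC(=O)c3c(OCc4ccccc4)cc(OCc4ccccc4)c(-c4cc(-c5cc(=O)c6c(OCc7ccccc7)cc(OCc7ccccc7)cc6o5)ccc4OC)c3O2)cc1
F2 | step 7 | 1-{4,6-bis(benzyloxy)-3-[5-(5,7-bis(benzyloxy)-4-oxo-4H-chromen-2-yl)-2-methoxyphenyl]-2-hydroxyphenyl}ethanone | CC(=O)c1c(O)c(-c2cc(-c3cc(=O)c4c(OCc5ccccc5)cc(OCc5ccccc5)cc4o3)ccc2OC)c(OCc2ccccc2)cc1OCc1ccccc1
F3 | step 3 | 2-acetyl-3,5-bis(benzyloxy)phenyl 3-bromo-4-methoxybenzoate | CC(=O)c1c(OC(=O)c2ccc(OC)c(Br)c2)cc(OCc2ccccc2)cc1OCc1ccccc1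
F4 | step 3 | 1-[2,4-bis(benzyloxy)-6-hydroxyphenyl]-3-(3-bromo-4-methoxyphenyl)propane-1,3-dione | COc1ccc(C(=O)CC(=O)c2c(O)cc(OCc3ccccc3)cc2OCc2ccccc2)cc1Br
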